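The earlier runs and the new flask come from a simulation for an exercise; noise was put on by code.

The pitfall here is to read beta's longer time as a longer road to full conversion; you asked for a quick number, and I start from what the charges allow.

in all of them: partner 0.332 M; free catalyst 8.8 mM

|  | substrate | temperature | remark | time |
|---|---|---|---|---|
| north-west | 0.24 M | 65 °C | run made earlier |  |
| west | 0.26 M | 80 °C | run made earlier |  |
| north | 0.28 M | 65 °C | run made earlier |  |
| beta | 0.35 M | 80 °C |  | 8.0 d |
| zeta | 0.20 M | 80 °C |  | 4.0 d |

| run | time / d | product / % |
|---|---|---|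
| north-west | 4.00 | 56 |
| north-west | 6.00 | 72 |
| north-west | 10.0 | 92 |
| north-west | 12.0 | 94 |
| north-west | 15.0 | 99 |
| west | 1.67 | 64 |
| west | 3.00 | 87 |
| west | 5.00 | 97 |
| west | 6.00 | 100 |
| west | 8.00 | 101 |
| north | 1.25 | 20 |
| north | 4.00 | 52 |
| north | 8.00 | 81 |
| north | 12.0 | 95 |
| north | 15.0 | 99 |

(each reading ± 1.5 percentage points)

- the numbers in the tables scatter by 1.5 percentage points (one standard deviation)

- which of the two ends with the higher amount of product, in percent of the substrate charged ("neither" if they lie within 2 percentage points) (beta / zeta / neither)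
- product at the end, in percent of the substrate charged, beta
- product at the end, in percent of the substrate charged, zeta

Follow one substrate molecule to product. I assume it uses up one partner molecule. The readings cannot test this, since every run held more partner than substrate. For beta, 0.332 M of partner against 0.35 M of substrate gives 94.9 %, and this ratio c(partner)/c(substrate), the ceiling on product as a share of the substrate charged, is what I carry. Partner is the limiting reagent in beta, whereas zeta's ratio is 166 %, so there the clock matters.

The west run stood at the same temperature as both flasks, and its 87 % at 3.00 d, read as first order, gives 0.680 d⁻¹. At that rate beta would convert 99.6 % of its substrate by its 8.0 d, which is above its ceiling, so I commit to the ceiling for beta. Zeta reaches 93.4 % in 4.0 d. With 94.9 % for beta and 93.4 % for zeta against a margin of 2 percentage points, my call is neither, though a scatter of 1.5 points sits on that one reading.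

The forecast gives 95 % for beta and 97.5 % for zeta, above my figure, with beta “slightly below zeta”, and so names zeta. The flasks give 94.9 % for beta and 94.2 % for zeta, so the answer is neither.

    substrate + free catalyst ⇌ catalyst intermediate A (K = 2.20 M⁻¹, k = 23.0 M⁻¹ h⁻¹, Ea = 73.0 kJ mol⁻¹, ΔH = −38.0 kJ mol⁻¹)
    catalyst intermediate A → catalyst intermediate B (k = 2.10 h⁻¹, Ea = 101 kJ mol⁻¹)
    partner + catalyst intermediate B ⇌ catalyst intermediate C (K = 9.10 M⁻¹, k = 570 M⁻¹ h⁻¹, Ea = 54.0 kJ mol⁻¹, ΔH = −41.0 kJ mol⁻¹)
    catalyst intermediate C → free catalyst + product (k = 82.0 h⁻¹, Ea = 100 kJ mol⁻¹)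
    (constants at 80 °C)

Beta sits on its ceiling of 94.9 %, with partner at 0 % at 8.00 d and product still 94.9 % at 80.0 d. In zeta at 0.999 d, catalyst intermediate A falls back 5.0 times faster than it goes on, so a bound substrate molecule goes forward with a chance of 16.7 %. At 4.00 d free catalyst, the resting state, holds 97.8 % of zeta's catalyst, and 5.7 % of its substrate remains. Zeta's recipe with 0.80 M of substrate has a ceiling of 41.5 %, and at 4.00 d that flask holds 41.5 % product with partner at 0 %.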